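**An easy step.** Past its peak, target fell in both earlier runs, and a loss proportional to what is present integrates to a plain exponential. So I read one quantity, the fade rate: the fraction of the target lost per hour after the peak.

| flask | substrate | partner | remark | time |
|---|---|---|---|---|
| north | 0.031 M | 0.0473 M (fed, over 4.0 h) | run made earlier; the fed solution adds 0.10 times the starting volume |  |
| east | 0.048 M | 0.0473 M (fed, over 4.0 h) | run made earlier; the fed solution adds 0.10 times the starting volume |  |
| gamma | 0.060 M | 0.0473 M | everything together at the start, the whole solution of partner included, so that from the start the volume is larger by 0.10 times the starting volume | 20 h |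
| epsilon | 0.043 M | 0.0473 M (fed, over 4.0 h) | the fed solution adds 0.10 times the starting volume | 20 h |

| run | time / h | target / % |
|---|---|---|
| north | 0.833 | 0 |
| north | 2.00 | 9 |
| north | 4.00 | 21 |
| north | 6.00 | 32 |
| north | 8.00 | 34 |
| north | 12.0 | 31 |
| north | 15.0 | 27 |
| east | 0.833 | 2 |
| east | 2.00 | 8 |
| east | 4.00 | 20 |
| east | 6.00 | 25 |
| east | 8.00 | 28 |
| east | 12.0 | 26 |
| east | 15.0 | 18 |

(standard deviation of a reading: 2 percentage points)

- the winner by amount of target, in percent of the substrate charged; "neither" if no more than 2 percentage points parts them (gamma / epsilon / neither)
- how much target is there at the end, in percent of the substrate charged: gamma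
- how much target is there at the end, in percent of the substrate charged: epsilon

- charges are per starting volume, the dose included; the dosed solution carries all of it

**The bracket.** From peak to last reading, the north run gave 0.0329 h⁻¹ and the east run 0.0631 h⁻¹. Epsilon's substrate lies between theirs. For my ceiling I ran north's last reading on at north's rate to 20 h, which gave 22.9% of the charge. For my floor I did the same with east, which gave 13.1%.

**Tightening it.** Epsilon stands 0.706 of the way from north to east, so its fade rate came to 0.0542 h⁻¹, and my estimate for epsilon to 15.7%. Gamma has more substrate than either run, so I gave it the same bracket with less trust. A bracket 9.8 percentage points wide named no winner against a margin of 2 points.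

**The forecast.** It said gamma 11%, below my floor, and epsilon 15%, inside the bracket, and it chose epsilon, in its words “Epsilon is probably ahead”.

**The flasks.** Gamma gave 18.6% and epsilon 18.8%, both inside the bracket, and the winner was neither.

    second intermediate → decomposed reagent (k = 2.00 × 10⁻⁵ s⁻¹)
    2 open intermediate → homo product (k = 0.00710 M⁻¹ s⁻¹)
    open intermediate + second intermediate ⇌ target (K = 180 M⁻¹, k = 0.00510 M⁻¹ s⁻¹)
    substrate → open intermediate (k = 2.20 × 10⁻⁴ s⁻¹)
    partner → second intermediate (k = 0.00100 s⁻¹)

**Not at rest.** Neither flask had stopped at 20 h, with target still at 18.6% in gamma and 18.8% in epsilon. In epsilon the relaxation half-life of the target step, taken by itself at that time, was 1.98 h, shorter than 20 h. Over ten times the time, my fade rate leaves 0.00109% of the charge as target in epsilon and 0.00108% in gamma. The flasks give 0% and 0%. Homo product rises from 75.7% to 99.7% in gamma and from 75.2% to 99.6% in epsilon.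

The readings were generated by integration for an exercise; scatter was added.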